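## The problem

The target **24** is a 2-aryl-3-(hydroxymethyl)-2,3-dihydrobenzofuran (rings A, B and C) that carries at C5 a 7-methoxy-5-(3-hydroxypropyl)benzofuran-2-yl unit (rings D and E) through the biaryl bond C5–C2'. Ring C is pentasubstituted: alkyl at C3a, O1 at C7a, methoxy at C7, the benzofuran at C5 and hydrogen only at C4 and C6. This pattern is awkward to reach by stepwise substitution of a benzene, because each group must be placed relative to the ring fusion. The two stereocentres, C2 (S) and C3 (R), are adjacent and trans. In an open chain this corresponds to an anti relation between the carbinol oxygen and the hydroxymethyl branch when aryl, C2, C3 and the future C3a form the backbone. C2 is a benzylic ether carbon para to the ring-A oxygen and can ionise under acid, strong base or oxidants. C3 is robust, so C3 can be used to control C2 but not the reverse, and no late step may be harsh towards the C2–O1 bond. Sensitive groups are the free phenol, the two primary alcohols and the electron-rich 2-arylbenzofuran; quinone-type oxidants would also dehydrogenate ring B. The enabling feature is that ring C is fused to ring B through the three-atom link O1–C2–C3. If O1 sits on C3 of a pyridazine that already carries the methoxy group at C4 and the benzofuran at C6, and C3 of the chain carries an ethynyl group, the six atoms of ring C are the four pyridazine carbons plus the two alkyne carbons, and rings B and C can be made together.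

## Retrosynthesis

**24 from 23.** No skeletal bond is cut; three O–Si bonds are. The phenol and the C3 hydroxymethyl group carry triisopropylsilyl groups and the remote propanol a tert-butyldimethylsilyl group, so one fluoride treatment ends the synthesis. Benzyl, p-methoxybenzyl or acetal groups would need hydrogenolysis, an oxidant or acid at the end, each of which threatens the C2–O1 bond or the benzofuran.

**23 from 21.** The bonds C3a–C7a and C4–C5 are cut and N2 is reinstated between C7a and C5, which gives the 3-alkynyloxypyridazine **21** (the forward reaction passes through the bridged adduct **22**). Cutting O1–C2 or C3–C3a instead would keep ring C as a pre-made arene and leave its substitution pattern to be bought or built. Here the pattern is read off a flat heterocycle whose positions are already differentiated. Two rings disappear and no stereocentre is involved. The forward reaction is a thermal intramolecular cycloaddition near 200 °C that must not ionise the benzylic C2–O bond.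

**21 from 9 and 19.** The aryl–oxygen bond O1–C7a is cut, giving the anti alkynol **9** and the chloropyridazine **19**. The other C–O bond (C2–O1) is the wrong one to form: alkylating a pyridazinone with a benzylic electrophile would favour nitrogen and lose the configuration at C2. Substitution at the heteroaryl carbon leaves C2 untouched. The forward step goes through the sodium alkoxide **20**. It needs a neighbouring silyl ether that does not migrate, which is why the branch carries triisopropylsilyl and not the smaller tert-butyldimethylsilyl group.

**9 from 2 and 7.** The C2–C3 bond is cut. Both stereocentres arise in this one step: the allenylzinc reagent **8**, formed from the enantiopure propargylic mesylate **7**, transfers its axial chirality to C3, and the cyclic transition state places the carbinol oxygen anti to the branch. An aldol route would need a later carbonyl-to-alkyne homologation on an epimerisable aldehyde, and an asymmetric alkynylation would set only one centre. Aldehyde **2** is silylated vanillin **1**. Mesylate **7** comes from the chiral pool: glyceraldehyde acetonide **3** is homologated to alkyne **4**, unmasked to diol **5**, silylated at the primary oxygen to **6** and mesylated.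

**19 from 15 and 16.** The bond between pyridazine C6 and benzofuran C2' (the future C5–C2' bond) is cut, giving the benzofuran **15** and 3,6-dichloro-4-methoxypyridazine **16**. Metalation of **15** at C2' (lithium **17**, then zinc **18**) and cross-coupling does this in one flask. Building the furan ring on an ethynylpyridazine would add steps on the heterocycle. The forward reaction must couple at C6–Cl only, leaving C3–Cl for the ether formation.

**15 from 10.** The furan ring of **15** is cut at O1'–C2' and C3'–C3a'. The benzofuran alcohol **14** comes from iodophenol **11** and a two-carbon alkyne by coupling and cyclisation (through **12** and **13**). **11** is the ortho-iodination product of dihydroconiferyl alcohol **10**, which already holds the methoxy group and the hydroxypropyl chain in the right places.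

## Roads not taken

**Alternative 1: oxidative ring contraction of a flavanone.** The cut is C3–C3a. The (2S)-flavanone **A1** would be treated with PhI(OAc)2 in acidic trimethyl orthoformate. The enol ether is attacked at C3, the aryl carbon C4a shifts from C4 to C3 with loss of iodobenzene, and the pyranone contracts to the trans ester **A2**.
- Merits: enantioenriched flavanones are accessible by catalytic asymmetric methods; the single centre C2 sets C3, with the ester able to equilibrate to trans; the step runs near room temperature; the C5 bromide allows a late, variable biaryl coupling.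
- Weak points: the acidic medium can open the flavanone to its chalcone and so erode C2. An electron-rich 2-aryl group invites the competing shift of that aryl group, which is why the phenol has to be a mesylate. Ester reduction, biaryl coupling and sulfonate cleavage still follow, and the pattern of ring C has to be present in the starting arene.
- Comparison: this road is better in temperature and in using catalytic asymmetric induction. The chosen plan sets against it that both centres are fixed in an open chain by a reagent of predictable sense, never sit next to a carbonyl or in acid, and that ring C appears with all five substituents and the biaryl bond in place.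

**Alternative 2: chromium carbene benzannulation of ring E.** Three bonds of ring E are cut (C6'–C7', C4'–C5', C3a'–C4'). The furyl carbene complex (CO)5Cr=C(OMe)(furyl) **A3** of zerovalent chromium, the silylated alkyne **A4** and one CO ligand would combine to the 4'-hydroxybenzofuran **A5**.
- Merits: ring E is assembled convergently from a simple terminal alkyne with predictable regiochemistry (the chain ends next to the new phenol), and no cross-coupling regiochemistry has to be solved.
- Weak points: **A3** already has to contain rings A, B and C with both stereocentres, so the key step addresses the easier half of the molecule. Chromium is stoichiometric, and the carbene complex must be made by organolithium chemistry on an advanced, base-sensitive intermediate. **A5** carries a superfluous 4'-hydroxyl that costs two further steps (sulfonylation, reduction).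
- Comparison: it is attractive only for avoiding the site-selective coupling of step 10. The chosen plan makes the benzofuran in three steps from a cheap phenol, carries no extra oxygen and uses its key step on rings B and C.

**Alternative 3: quinone methide cyclisation.** The cut is O1–C2. Ag2O would oxidise the 4-alkylguaiacol unit of **A6** to its para-quinone methide, and the ortho phenol of ring C would add to the exocyclic carbon to give **A7**, trans by preference.
- Merits: biomimetic, mild, no protection of either phenol, and a bromide for the later coupling. The ring-forming event is shorter and gentler than a 200 °C cycloaddition, and in this respect the road is better.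
- Weak points: the C3 centre of **A6**, flanked by two different aryl-bearing carbons, has to be made enantioselectively beforehand in several steps. The quinone methide has a hydrogen at C3 and can tautomerise to the styrene, which erases that centre. Ag2O may also oxidise the ring-C phenol. The trans selectivity rests on thermodynamic preference alone, and **A7** has a free phenol para to the new benzylic ether during the subsequent coupling.
- Comparison: the chosen plan sets C2 kinetically in the same step as C3, never places C3 next to an oxidised carbon, and builds the pattern of ring C instead of buying it.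

Key step: step 12

## Route

Remark: ring positions are numbered as in the target (O1, C2, C3, C3a, C4 to C7, C7a for rings B and C; primed numbers for the benzofuran).

Remark: the sense of chirality transfer in step 6 is assumed to follow the accepted course for propargylic mesylates (anti SN2' attack of zerovalent palladium, transfer to zinc with retention, syn SE2' addition to the aldehyde); on that basis the (S)-mesylate 7 gives the (2R) centre of 9.

Remark: aldehyde 3 oligomerises on storage and would be used freshly distilled.

Step 1
Reactants: 1 vanillin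
Product: 2 3-methoxy-4-(triisopropylsilyloxy)benzaldehyde
Conditions: TIPSCl, imidazole, CH2Cl2, 0 °C to rt
Reagents that add atoms: chlorotriisopropylsilane (TIPSCl), CC(C)[Si](Cl)(C(C)C)C(C)C
Why: Imidazole-promoted silylation of a phenol; the bulky aryl silyl ether should tolerate Et2Zn, the alkoxide of step 11 and the thermal step, and leaves the aldehyde free.

Step 2
Reactants: 3 (R)-2,2-dimethyl-1,3-dioxolane-4-carbaldehyde
Product: 4 (S)-4-ethynyl-2,2-dimethyl-1,3-dioxolane
Conditions: dimethyl (1-diazo-2-oxopropyl)phosphonate, K2CO3, MeOH, 0 °C to rt
Reagents that add atoms: dimethyl (1-diazo-2-oxopropyl)phosphonate (Ohira–Bestmann reagent), COP(=O)(OC)C(=[N+]=[N-])C(C)=O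
Why: Ohira–Bestmann variant of the Seyferth–Gilbert homologation, mild enough for an α-alkoxy aldehyde; the stereocentre is not touched and its descriptor changes from R to S only because ethynyl ranks below CH2O.

Step 3
Reactants: 4 (S)-4-ethynyl-2,2-dimethyl-1,3-dioxolane
Product: 5 (S)-but-3-yne-1,2-diol
Conditions: Dowex 50W-X8 (H+), MeOH–H2O, rt
Reagents that add atoms: none
Why: Acid-catalysed acetal hydrolysis; the resin is filtered off so the water-soluble diol needs no aqueous extraction, and the volatile alkyne 4 can be carried in solution.

Step 4
Reactants: 5 (S)-but-3-yne-1,2-diol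
Product: 6 (S)-1-(triisopropylsilyloxy)but-3-yn-2-ol
Conditions: TIPSCl, imidazole, CH2Cl2, 0 °C
Reagents that add atoms: chlorotriisopropylsilane (TIPSCl), CC(C)[Si](Cl)(C(C)C)C(C)C
Why: Selective silylation of the primary hydroxyl of a 1,2-diol by a bulky silyl chloride; triisopropylsilyl is chosen because it resists O-to-O migration to a neighbouring alkoxide (step 11).

Step 5
Reactants: 6 (S)-1-(triisopropylsilyloxy)but-3-yn-2-ol
Product: 7 (S)-1-(triisopropylsilyloxy)but-3-yn-2-yl methanesulfonate
Conditions: MsCl, Et3N, CH2Cl2, −78 °C
Reagents that add atoms: methanesulfonyl chloride (MsCl), CS(=O)(=O)Cl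
Why: Sulfonylation of a secondary propargylic alcohol at low temperature; the C–O bond is not broken, so the configuration is retained.

Step 6
Reactants: 7 (S)-1-(triisopropylsilyloxy)but-3-yn-2-yl methanesulfonate; 2 3-methoxy-4-(triisopropylsilyloxy)benzaldehyde
Product: 9 (1S,2R)-1-[3-methoxy-4-(triisopropylsilyloxy)phenyl]-2-[(triisopropylsilyloxy)methyl]but-3-yn-1-ol, via allenylzinc reagent 8 (not isolated)
Conditions: Pd(OAc)2 (5 mol %), PPh3 (5 mol %), Et2Zn (3 equiv), THF, −78 to −20 °C
Reagents that add atoms: none
Why: Marshall–Tamaru propargylation: zerovalent palladium displaces the mesylate anti (SN2'), Et2Zn takes over the allenyl group to give the (P)-allenylzinc 8, and this adds to the aldehyde through a cyclic syn SE2' transition state. The axis sets the propargylic centre as R, and the aryl group of the aldehyde avoids the CH2OSi group, so the hydroxyl ends anti to the branch (carbinol centre S).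

Step 7
Reactants: 10 dihydroconiferyl alcohol
Product: 11 4-(3-hydroxypropyl)-2-iodo-6-methoxyphenol
Conditions: I2, KI, NaHCO3, H2O–THF, 0 °C to rt
Reagents that add atoms: iodine, II
Why: Electrophilic aromatic iodination of the phenoxide; the para position is blocked by the chain, so iodine should enter the only free position ortho to the hydroxyl, and the primary alcohol is inert.

Step 8
Reactants: 11 4-(3-hydroxypropyl)-2-iodo-6-methoxyphenol
Product: 14 3-(7-methoxy-1-benzofuran-5-yl)propan-1-ol, via silylalkynylphenol 12 (not isolated), via 2-ethynylphenol 13 (not isolated)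
Conditions: TMS-acetylene, Pd(PPh3)2Cl2 (cat.), CuI (cat.), Et3N, THF, rt; then TBAF, 60 °C
Reagents that add atoms: ethynyltrimethylsilane, C#C[Si](C)(C)C
Why: Sonogashira coupling followed by fluoride desilylation and 5-endo-dig cyclisation of the ortho-ethynylphenoxide, a standard benzofuran annulation that leaves C2' unsubstituted for the next metalation.

Step 9
Reactants: 14 3-(7-methoxy-1-benzofuran-5-yl)propan-1-ol
Product: 15 tert-butyl[3-(7-methoxy-1-benzofuran-5-yl)propoxy]dimethylsilane
Conditions: TBSCl, imidazole, DMF, rt
Reagents that add atoms: tert-butylchlorodimethylsilane (TBSCl), CC(C)(C)[Si](C)(C)Cl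
Why: Silylation of a primary alcohol; this remote ether never sits next to an alkoxide, so the cheaper group suffices and comes off with the others at the end.

Step 10
Reactants: 15 tert-butyl[3-(7-methoxy-1-benzofuran-5-yl)propoxy]dimethylsilane; 16 3,6-dichloro-4-methoxypyridazine
Product: 19 6-{5-[3-(tert-butyldimethylsilyloxy)propyl]-7-methoxy-1-benzofuran-2-yl}-3-chloro-4-methoxypyridazine, via 2-lithiobenzofuran 17 (not isolated), via benzofuran-2-ylzinc chloride 18 (not isolated)
Conditions: n-BuLi, THF, −78 °C; ZnCl2, −78 to 0 °C; then 16 (1.2 equiv), Pd(PPh3)4 (5 mol %), THF, 50 °C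
Reagents that add atoms: none
Why: Deprotonation at C2' (the most acidic C–H of a benzofuran), lithium-to-zinc exchange and Negishi cross-coupling. Oxidative addition of zerovalent palladium should prefer the C6–Cl bond, which is unhindered and not ortho to the donating methoxy group, and the slight excess of 16 limits double coupling.

Step 11
Reactants: 9 (1S,2R)-1-[3-methoxy-4-(triisopropylsilyloxy)phenyl]-2-[(triisopropylsilyloxy)methyl]but-3-yn-1-ol; 19 6-{5-[3-(tert-butyldimethylsilyloxy)propyl]-7-methoxy-1-benzofuran-2-yl}-3-chloro-4-methoxypyridazine
Product: 21 6-{5-[3-(tert-butyldimethylsilyloxy)propyl]-7-methoxy-1-benzofuran-2-yl}-4-methoxy-3-({(1S,2R)-1-[3-methoxy-4-(triisopropylsilyloxy)phenyl]-2-[(triisopropylsilyloxy)methyl]but-3-yn-1-yl}oxy)pyridazine, via sodium alkoxide 20 (not isolated)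
Conditions: NaH (1.05 equiv), THF–DMF, 0 °C; then 19, 0 °C to rt
Reagents that add atoms: none
Why: Nucleophilic aromatic substitution (addition–elimination) at C3, the only carbon with a leaving group and activated by the adjacent ring nitrogen. The carbinol C–O bond is not broken, so C2 keeps its configuration, and the triisopropylsilyl ether next to the alkoxide should not migrate.

Step 12
Reactants: 21 6-{5-[3-(tert-butyldimethylsilyloxy)propyl]-7-methoxy-1-benzofuran-2-yl}-4-methoxy-3-({(1S,2R)-1-[3-methoxy-4-(triisopropylsilyloxy)phenyl]-2-[(triisopropylsilyloxy)methyl]but-3-yn-1-yl}oxy)pyridazine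
Product: 23 (2S,3R)-5-{5-[3-(tert-butyldimethylsilyloxy)propyl]-7-methoxy-1-benzofuran-2-yl}-7-methoxy-2-[3-methoxy-4-(triisopropylsilyloxy)phenyl]-3-[(triisopropylsilyloxy)methyl]-2,3-dihydro-1-benzofuran, via diazabicyclooctatriene adduct 22 (not isolated)
Conditions: N,N-diethylaniline (0.02 M), 200 °C, sealed tube, Ar
Reagents that add atoms: none
Why: The 1,2-diazine of 21 is the electron-poor 4π component and the tethered terminal alkyne the 2π component of an intramolecular inverse-electron-demand Diels–Alder reaction: pyridazine C3 and C6 bond to the internal and terminal alkyne carbons to give the 2,3-diazabicyclo[2.2.2]octatriene 22, which loses N2 by retro-[4+2] and is aromatic at once, so no oxidant is needed. The closest known reaction type is the thermal conversion of 3-(but-3-ynyloxy)pyridazines into 2,3-dihydrobenzofurans, which uses the same three-atom O–C–C tether. Ring B closes as the five-membered tether ring of the cycloaddition (bond C3a–C7a); ring C is formed by the cycloaddition–cycloreversion pair (bonds C3a–C7a and C4–C5), the four pyridazine carbons becoming C7a, C7 (OMe), C6 (H) and C5 (benzofuranyl). No stereocentre is created: C2 and C3 are spectators on the tether, and the two bridgehead centres of 22 vanish with N2, so both faces of approach lead to 23. The selectivity needed is regiochemical: the short tether allows only the fused orientation, so the pattern of ring C is fixed by the pyridazine, and the two tether substituents favour the folded, reactive conformer. The basic, acid-free solvent is chosen so that the electron-rich benzylic C2–O bond does not ionise at this temperature.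

Step 13
Reactants: 23 (2S,3R)-5-{5-[3-(tert-butyldimethylsilyloxy)propyl]-7-methoxy-1-benzofuran-2-yl}-7-methoxy-2-[3-methoxy-4-(triisopropylsilyloxy)phenyl]-3-[(triisopropylsilyloxy)methyl]-2,3-dihydro-1-benzofuran
Product: 24 4-[(2S,3R)-3-(hydroxymethyl)-5-[5-(3-hydroxypropyl)-7-methoxy-1-benzofuran-2-yl]-7-methoxy-2,3-dihydro-1-benzofuran-2-yl]-2-methoxyphenol
Conditions: TBAF (5 equiv), AcOH (5 equiv), THF, 0 °C to rt
Reagents that add atoms: none
Why: Fluoride-mediated cleavage of all three silyl ethers in one operation; acetic acid keeps the liberated phenol protonated, so the para-hydroxybenzylic ether of ring B should not open through a quinone methide.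

## Compound list

1 | vanillin (4-hydroxy-3-methoxybenzaldehyde) | COc1cc(C=O)ccc1O | starting material
2 | 3-methoxy-4-(triisopropylsilyloxy)benzaldehyde | COc1cc(C=O)ccc1O[Si](C(C)C)(C(C)C)C(C)C | intermediate
3 | (R)-2,2-dimethyl-1,3-dioxolane-4-carbaldehyde | O=C[C@H]1COC(C)(C)O1 | starting material
4 | (S)-4-ethynyl-2,2-dimethyl-1,3-dioxolane | C#C[C@H]1COC(C)(C)O1 | intermediate
5 | (S)-but-3-yne-1,2-diol | C#C[C@H](O)CO | intermediate
6 | (S)-1-(triisopropylsilyloxy)but-3-yn-2-ol | C#C[C@H](O)CO[Si](C(C)C)(C(C)C)C(C)C | intermediate
7 | (S)-1-(triisopropylsilyloxy)but-3-yn-2-yl methanesulfonate | C#C[C@H](OS(C)(=O)=O)CO[Si](C(C)C)(C(C)C)C(C)C | intermediate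
8 | ethyl[(P)-4-(triisopropylsilyloxy)buta-1,2-dien-1-yl]zinc (not isolated) | CC[Zn]C([H])=[C@@]=C([H])CO[Si](C(C)C)(C(C)C)C(C)C | intermediate
9 | (1S,2R)-1-[3-methoxy-4-(triisopropylsilyloxy)phenyl]-2-[(triisopropylsilyloxy)methyl]but-3-yn-1-ol (anti) | COc1cc([C@@H](O)[C@H](C#C)CO[Si](C(C)C)(C(C)C)C(C)C)ccc1O[Si](C(C)C)(C(C)C)C(C)C | intermediate
10 | dihydroconiferyl alcohol (4-(3-hydroxypropyl)-2-methoxyphenol) | COc1cc(CCCO)ccc1O | starting material
11 | 4-(3-hydroxypropyl)-2-iodo-6-methoxyphenol | COc1cc(CCCO)cc(I)c1O | intermediate
12 | 4-(3-hydroxypropyl)-2-methoxy-6-[(trimethylsilyl)ethynyl]phenol (not isolated) | COc1cc(CCCO)cc(C#C[Si](C)(C)C)c1O | intermediate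
13 | 2-ethynyl-4-(3-hydroxypropyl)-6-methoxyphenol (not isolated) | COc1cc(CCCO)cc(C#C)c1O | intermediate
14 | 3-(7-methoxy-1-benzofuran-5-yl)propan-1-ol | COc1cc(CCCO)cc2ccoc12 | intermediate
15 | tert-butyl[3-(7-methoxy-1-benzofuran-5-yl)propoxy]dimethylsilane | COc1cc(CCCO[Si](C)(C)C(C)(C)C)cc2ccoc12 | intermediate
16 | 3,6-dichloro-4-methoxypyridazine | COc1cc(Cl)nnc1Cl | starting material
17 | {5-[3-(tert-butyldimethylsilyloxy)propyl]-7-methoxy-1-benzofuran-2-yl}lithium (not isolated) | [Li]c1cc2cc(CCCO[Si](C)(C)C(C)(C)C)cc(OC)c2o1 | intermediate
18 | {5-[3-(tert-butyldimethylsilyloxy)propyl]-7-methoxy-1-benzofuran-2-yl}zinc chloride (not isolated) | Cl[Zn]c1cc2cc(CCCO[Si](C)(C)C(C)(C)C)cc(OC)c2o1 | intermediate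
19 | 6-{5-[3-(tert-butyldimethylsilyloxy)propyl]-7-methoxy-1-benzofuran-2-yl}-3-chloro-4-methoxypyridazine | COc1cc(-c2cc3cc(CCCO[Si](C)(C)C(C)(C)C)cc(OC)c3o2)nnc1Cl | intermediate
20 | sodium (1S,2R)-1-[3-methoxy-4-(triisopropylsilyloxy)phenyl]-2-[(triisopropylsilyloxy)methyl]but-3-yn-1-olate (not isolated) | COc1cc([C@@H]([O-])[C@H](C#C)CO[Si](C(C)C)(C(C)C)C(C)C)ccc1O[Si](C(C)C)(C(C)C)C(C)C.[Na+] | intermediate
21 | 6-{5-[3-(tert-butyldimethylsilyloxy)propyl]-7-methoxy-1-benzofuran-2-yl}-4-methoxy-3-({(1S,2R)-1-[3-methoxy-4-(triisopropylsilyloxy)phenyl]-2-[(triisopropylsilyloxy)methyl]but-3-yn-1-yl}oxy)pyridazine | COc1cc([C@@H](Oc2nnc(-c3cc4cc(CCCO[Si](C)(C)C(C)(C)C)cc(OC)c4o3)cc2OC)[C@H](C#C)CO[Si](C(C)C)(C(C)C)C(C)C)ccc1O[Si](C(C)C)(C(C)C)C(C)C | intermediate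
22 | 2,3-diazabicyclo[2.2.2]octa-2,5,7-triene cycloadduct of 21, fused to ring B through the bridgehead C7a and the alkene carbon C3a; either bridgehead configuration (not isolated) | COc1cc([C@H]2OC34N=NC(c5cc6cc(CCCO[Si](C)(C)C(C)(C)C)cc(OC)c6o5)(C=C3OC)C=C4[C@@H]2CO[Si](C(C)C)(C(C)C)C(C)C)ccc1O[Si](C(C)C)(C(C)C)C(C)C | intermediate
23 | (2S,3R)-5-{5-[3-(tert-butyldimethylsilyloxy)propyl]-7-methoxy-1-benzofuran-2-yl}-7-methoxy-2-[3-methoxy-4-(triisopropylsilyloxy)phenyl]-3-[(triisopropylsilyloxy)methyl]-2,3-dihydro-1-benzofuran | COc1cc([C@H]2Oc3c(OC)cc(-c4cc5cc(CCCO[Si](C)(C)C(C)(C)C)cc(OC)c5o4)cc3[C@@H]2CO[Si](C(C)C)(C(C)C)C(C)C)ccc1O[Si](C(C)C)(C(C)C)C(C)C | intermediate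
24 | 4-[(2S,3R)-3-(hydroxymethyl)-5-[5-(3-hydroxypropyl)-7-methoxy-1-benzofuran-2-yl]-7-methoxy-2,3-dihydro-1-benzofuran-2-yl]-2-methoxyphenol | COc1cc([C@H]2Oc3c(OC)cc(-c4cc5cc(CCCO)cc(OC)c5o4)cc3[C@@H]2CO)ccc1O | target

## Step count and risks

Total: 13 steps. Longest linear sequence: 8 steps (from 3 through steps 2 to 6 and 11 to 13).

**Step 12 (key step).** The diazine carries two alkoxy groups and an electron-rich hetaryl group, so the cycloaddition may be slow. During long heating the benzylic C2–O bond, activated by the para silyloxy group, may ionise, which would cause oxygen-to-nitrogen migration of the benzylic group, loss of configuration at C2 or elimination. The fallback sets out from 21 and returns at 24. The phenolic silyl group of 21 would be removed selectively with one equivalent of acetic acid-buffered TBAF at low temperature (aryl silyl ethers are cleaved much faster than alkyl ones) to give the free phenol F1. F1 would be acetylated in the same flask (Ac2O, pyridine) to the aryl acetate F2. With the ring-A oxygen now an acceptor, ionisation is disfavoured and the cycloaddition of F2 can be driven harder to the cycloadduct acetate F3. TBAF in THF–methanol would then cleave the two alkyl silyl ethers and methanolyse the aryl acetate in one operation to give 24.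

**Step 6.** With an aromatic aldehyde the anti preference of the allenylzinc addition may be modest. The zinc reagent may also lose its β-silyloxy group by elimination from its propargyl form, and ethyl transfer from Et2Zn to the aldehyde can compete. The fallback sets out from 6 and returns at 9. Alcohol 6 would be converted with methyl chloroformate and pyridine into the methyl carbonate F4. Copper-catalysed SN2' borylation with B2pin2 (CuOtBu, Xantphos), which also proceeds with anti displacement, would give the isolable (P)-allenylboronate F5. F5 would add to aldehyde 2 on warming, without additive, through a compact boron-centred cyclic transition state of the same stereochemical sense, giving 9.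

**Step 10.** Oxidative addition may occur in part at the C3–Cl bond, or a second coupling may follow the first, giving regioisomeric or doubly arylated material that is hard to separate. The fallback sets out from 15 and returns at 19. Benzofuran 15 would be lithiated as before and quenched with 2-isopropoxy-4,4,5,5-tetramethyl-1,3,2-dioxaborolane to give the pinacol boronate F6. Suzuki–Miyaura coupling (Pd(PPh3)4, Na2CO3, dioxane–water) with 6-chloro-4-methoxypyridazin-3(2H)-one F7, in which C3 is a carbonyl and only C6 bears a halogen, would give the pyridazinone F8. Deoxychlorination with PPh3 and N-chlorosuccinimide in dioxane, neutral conditions that the silyl ether should tolerate, would give 19.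

**Step 11.** The chloride is flanked by a methoxy group and the alkoxide is hindered, so substitution may be slow. A long-lived alkoxide allows silyl migration, base-induced isomerisation of the alkyne, or attack at C4 with exchange of the methoxy group. The fallback sets out from 19 and returns at 21. NaSMe in DMF would convert 19 into the methyl sulfide F9, and mCPBA buffered with NaHCO3 would oxidise it to the methyl sulfone F10. The sulfinate is a far better leaving group and would be displaced by alkoxide 20 at or below 0 °C to give 21.

## Further compounds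

F1 | step 12 | 4-[(1S,2R)-1-({6-[5-(3-(tert-butyldimethylsilyloxy)propyl)-7-methoxy-1-benzofuran-2-yl]-4-methoxypyridazin-3-yl}oxy)-2-[(triisopropylsilyloxy)methyl]but-3-yn-1-yl]-2-methoxyphenol | COc1cc([C@@H](Oc2nnc(-c3cc4cc(CCCO[Si](C)(C)C(C)(C)C)cc(OC)c4o3)cc2OC)[C@H](C#C)CO[Si](C(C)C)(C(C)C)C(C)C)ccc1O
F2 | step 12 | aryl acetate of F1 (4-acetoxy-3-methoxyphenyl analogue of 21) | COc1cc([C@@H](Oc2nnc(-c3cc4cc(CCCO[Si](C)(C)C(C)(C)C)cc(OC)c4o3)cc2OC)[C@H](C#C)CO[Si](C(C)C)(C(C)C)C(C)C)ccc1OC(C)=O
F3 | step 12 | 4-[(2S,3R)-5-{5-[3-(tert-butyldimethylsilyloxy)propyl]-7-methoxy-1-benzofuran-2-yl}-7-methoxy-3-[(triisopropylsilyloxy)methyl]-2,3-dihydro-1-benzofuran-2-yl]-2-methoxyphenyl acetate | COc1cc([C@H]2Oc3c(OC)cc(-c4cc5cc(CCCO[Si](C)(C)C(C)(C)C)cc(OC)c5o4)cc3[C@@H]2CO[Si](C(C)C)(C(C)C)C(C)C)ccc1OC(C)=O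
F4 | step 6 | methyl (S)-1-(triisopropylsilyloxy)but-3-yn-2-yl carbonate | C#C[C@H](OC(=O)OC)CO[Si](C(C)C)(C(C)C)C(C)C
F5 | step 6 | (P)-4,4,5,5-tetramethyl-2-[4-(triisopropylsilyloxy)buta-1,2-dien-1-yl]-1,3,2-dioxaborolane | CC1(C)OB(OC1(C)C)C([H])=[C@@]=C([H])CO[Si](C(C)C)(C(C)C)C(C)C
F6 | step 10 | tert-butyl{3-[7-methoxy-2-(4,4,5,5-tetramethyl-1,3,2-dioxaborolan-2-yl)-1-benzofuran-5-yl]propoxy}dimethylsilane | COc1cc(CCCO[Si](C)(C)C(C)(C)C)cc2cc(B3OC(C)(C)C(C)(C)O3)oc12
F7 | step 10 | 6-chloro-4-methoxypyridazin-3(2H)-one | COc1cc(Cl)n[nH]c1=O
F8 | step 10 | 6-{5-[3-(tert-butyldimethylsilyloxy)propyl]-7-methoxy-1-benzofuran-2-yl}-4-methoxypyridazin-3(2H)-one | COc1cc(-c2cc3cc(CCCO[Si](C)(C)C(C)(C)C)cc(OC)c3o2)n[nH]c1=O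
F9 | step 11 | 6-{5-[3-(tert-butyldimethylsilyloxy)propyl]-7-methoxy-1-benzofuran-2-yl}-4-methoxy-3-(methylsulfanyl)pyridazine | COc1cc(-c2cc3cc(CCCO[Si](C)(C)C(C)(C)C)cc(OC)c3o2)nnc1SC
F10 | step 11 | 6-{5-[3-(tert-butyldimethylsilyloxy)propyl]-7-methoxy-1-benzofuran-2-yl}-4-methoxy-3-(methylsulfonyl)pyridazine | COc1cc(-c2cc3cc(CCCO[Si](C)(C)C(C)(C)C)cc(OC)c3o2)nnc1S(C)(=O)=O
A1 | alternative 1 | (2S)-6-bromo-8-methoxy-2-[3-methoxy-4-(methanesulfonyloxy)phenyl]-2,3-dihydro-4H-1-benzopyran-4-one | COc1cc([C@@H]2CC(=O)c3cc(Br)cc(OC)c3O2)ccc1OS(C)(=O)=O
A2 | alternative 1 | methyl (2S,3S)-trans-5-bromo-7-methoxy-2-[3-methoxy-4-(methanesulfonyloxy)phenyl]-2,3-dihydro-1-benzofuran-3-carboxylate | COc1cc([C@H]2Oc3c(OC)cc(Br)cc3[C@@H]2C(=O)OC)ccc1OS(C)(=O)=O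
A3 | alternative 2 | pentacarbonyl{methoxy[5-((2S,3R)-3-[(tert-butyldimethylsilyloxy)methyl]-7-methoxy-2-[3-methoxy-4-(triisopropylsilyloxy)phenyl]-2,3-dihydro-1-benzofuran-5-yl)furan-2-yl]methylidene}chromium, (CO)5Cr=C(OMe)(furyl) | COc1cc([C@H]2Oc3c(OC)cc(-c4ccc(C(OC)=[Cr](=C=O)(=C=O)(=C=O)(=C=O)=C=O)o4)cc3[C@@H]2CO[Si](C)(C)C(C)(C)C)ccc1O[Si](C(C)C)(C(C)C)C(C)C
A4 | alternative 2 | tert-butyldimethyl(pent-4-yn-1-yloxy)silane | C#CCCCO[Si](C)(C)C(C)(C)C
A5 | alternative 2 | 4'-hydroxy derivative of the tris-silylated target (TBS on both primary oxygens, TIPS on the phenol) | COc1cc([C@H]2Oc3c(OC)cc(-c4cc5c(O)c(CCCO[Si](C)(C)C(C)(C)C)cc(OC)c5o4)cc3[C@@H]2CO[Si](C)(C)C(C)(C)C)ccc1O[Si](C(C)C)(C(C)C)C(C)C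
A6 | alternative 3 | 4-bromo-2-[(2R)-1-(tert-butyldimethylsilyloxy)-3-(4-hydroxy-3-methoxyphenyl)propan-2-yl]-6-methoxyphenol | COc1cc(C[C@@H](CO[Si](C)(C)C(C)(C)C)c2cc(Br)cc(OC)c2O)ccc1O
A7 | alternative 3 | (2S,3R)-5-bromo-3-[(tert-butyldimethylsilyloxy)methyl]-2-(4-hydroxy-3-methoxyphenyl)-7-methoxy-2,3-dihydro-1-benzofuran | COc1cc([C@H]2Oc3c(OC)cc(Br)cc3[C@@H]2CO[Si](C)(C)C(C)(C)C)ccc1O
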